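**Plan**

- Retrosynthetic cuts, in order: the four phenolic O–benzyl bonds and the ester O–CH3 bond; the ring C2–C3 bond of the oxolane (CO2Me-bearing carbon to benzylic carbon); the carboxylate O–CH2 bond and the carbinol ester C–O bond of a glycolate bridge; the C–CO2H bond of an α-arylidene-β-hydroxy acid; the carbinol–alkyne C–C bond.
- Enabling feature: in the oxolane, C3 is allylic to the exocyclic C4=CH–aryl bond, and C2 is the α-carbon of a carboxyl group that also carries ring oxygen O1, so C2–C3 is the retron of an ester-enolate [3,3] shift. Because O1–C5(=O) already ties C2 to C4, the precursor is a seven-membered 1,4-dioxepane-2,5-dione and the shift contracts it to the five-membered lactone.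
- Forward: aldehyde → aryl alkyne → (R)-diaryl propargylic alcohol → (E)-hydroxy acid → bromoacetate → seven-membered dilactone → Ireland–Claisen ring contraction (the lactone, the only ring of the target, arises here) → methyl ester → debenzylation.
- Stereochemistry: one carbinol centre from catalytic asymmetric alkynylation; the E-alkene of the precursor from syn-addition of H and CO2 across the alkyne; the rearrangement transfers the carbinol centre to C2 (S) and C3 (R), cis to each other, and fixes the Z-arylidene.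

Key step: step 6

Assumption: the (S,S) antipode of the ProPhenol ligand is taken to deliver the alkynyl group to the Si face of aldehyde 1 (R carbinol); should the sense be the reverse, the (R,R) ligand is used with no other change.

Step 1
Reactants: 1 3,4-bis(benzyloxy)benzaldehyde
Product: 2 1,2-bis(benzyloxy)-4-ethynylbenzene
Conditions: Ohira–Bestmann reagent (1.3 equiv), K2CO3 (2 equiv), MeOH/THF, 0 °C to rt
Reagents that add atoms: dimethyl (1-diazo-2-oxopropyl)phosphonate, CC(=O)C(=[N+]=[N-])P(=O)(OC)OC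
Why: Seyferth–Gilbert homologation in its Ohira–Bestmann form: methanolysis of the reagent gives the diazomethylphosphonate anion, which adds to the aldehyde, loses dimethyl phosphate and N2, and the alkylidene carbene gives the terminal alkyne by 1,2-H shift; benzyl ethers are inert to K2CO3/MeOH.

Step 2
Reactants: 2 1,2-bis(benzyloxy)-4-ethynylbenzene, 1 3,4-bis(benzyloxy)benzaldehyde
Product: 4 (1R)-1,3-bis[3,4-bis(benzyloxy)phenyl]prop-2-yn-1-ol, via alkynyl(methyl)zinc 3 (not isolated)
Conditions: Me2Zn, (S,S)-ProPhenol (10 mol %), Ph3P=O (20 mol %), toluene, 0–4 °C; aq. NH4Cl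
Reagents that add atoms: dimethylzinc, C[Zn]C (its Zn–CH3 unit is present in 3 only)
Why: Catalytic enantioselective addition of an alkynylzinc reagent to an aryl aldehyde (Zn2–ProPhenol catalyst formed from Me2Zn and the ligand); the ligand directs MeZn–C≡C–Ar to the Si face of the aldehyde, which sets the R carbinol centre.

Step 3
Reactants: 4 (1R)-1,3-bis[3,4-bis(benzyloxy)phenyl]prop-2-yn-1-ol
Product: 5 (2E)-3-[3,4-bis(benzyloxy)phenyl]-2-{(R)-[3,4-bis(benzyloxy)phenyl](hydroxy)methyl}prop-2-enoic acid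
Conditions: Ni(cod)2 (5 mol %), CsF, Et2Zn (3.5 equiv), CO2 (1 atm), MeCN, 60 °C; cold aq. citric acid
Reagents that add atoms: carbon dioxide, O=C=O
Why: Ni-catalysed three-component syn-hydrocarboxylation of an aryl alkyne with Et2Zn and CO2: oxidative cyclisation of zerovalent nickel with alkyne and CO2 puts the aryl-bearing carbon on nickel and the carboxyl on the carbon next to the carbinol (ROZnEt) carbon, and ethyl transfer, β-hydride elimination and C–H reductive elimination deliver H cis to the carboxylate, so the aryl ends up trans to CO2H (E) and the carbinol centre is untouched.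

Step 4
Reactants: 5 (2E)-3-[3,4-bis(benzyloxy)phenyl]-2-{(R)-[3,4-bis(benzyloxy)phenyl](hydroxy)methyl}prop-2-enoic acid
Product: 7 (2E)-3-[3,4-bis(benzyloxy)phenyl]-2-{(R)-[3,4-bis(benzyloxy)phenyl][(bromoacetyl)oxy]methyl}prop-2-enoic acid, via mixed anhydride 6 (not isolated)
Conditions: BrCH2COBr (1.3 equiv), 2,6-lutidine, CH2Cl2, −30 to 0 °C; pH 7 buffer
Reagents that add atoms: bromoacetyl bromide, BrCC(Br)=O
Why: O-acylation with an acyl bromide: the carboxylate is acylated first to mixed anhydride 6, whose bromoacetyl group passes to the neighbouring carbinol oxygen through a six-membered transition state, which frees the acid and retains the stereocentre because its C–O bond is not broken.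

Step 5
Reactants: 7 (2E)-3-[3,4-bis(benzyloxy)phenyl]-2-{(R)-[3,4-bis(benzyloxy)phenyl][(bromoacetyl)oxy]methyl}prop-2-enoic acid
Product: 8 (6E,7R)-7-[3,4-bis(benzyloxy)phenyl]-6-{[3,4-bis(benzyloxy)phenyl]methylidene}-1,4-dioxepane-2,5-dione
Conditions: Cs2CO3 (1.5 equiv), DMF (0.003 M, slow addition), rt
Reagents that add atoms: none
Why: Intramolecular alkylation of the carboxylate RCO2Cs at the primary α-bromo ester (SN2, 7-exo-tet) under high dilution closes the dilactone; neither the stereocentre nor the alkene takes part.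

Step 6
Reactants: 8 (6E,7R)-7-[3,4-bis(benzyloxy)phenyl]-6-{[3,4-bis(benzyloxy)phenyl]methylidene}-1,4-dioxepane-2,5-dione
Product: 11 (2S,3R,4Z)-3-[3,4-bis(benzyloxy)phenyl]-4-{[3,4-bis(benzyloxy)phenyl]methylidene}-5-oxooxolane-2-carboxylic acid, via silyl ketene acetal 9 (not isolated), via trimethylsilyl ester 10 (not isolated)
Conditions: TMSCl/Et3N, THF, −78 °C, then LiN(SiMe3)2 (1.3 equiv); warm to rt, then toluene, 80 °C; aq. citric acid/THF
Reagents that add atoms: chlorotrimethylsilane, C[Si](C)(C)Cl (silyl group present in 9 and 10 only; lost on work-up)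
Why: Proposed new method: LiN(SiMe3)2 removes a proton from the only enolisable position of 8, the glycolate CH2 (C3), and the enolate is silylated at once to the ring-held ketene acetal 9, whose C3=C2(OSi)–O1 unit and allylic C7–O1/C6=CH–aryl unit undergo a concerted suprafacial [3,3] shift that joins C3 to the arylidene carbon and breaks C7–O1, contracting the seven-membered ring to lactone 10 (hydrolysed to 11 on work-up). The closest known reaction types are the Ireland–Claisen ring contraction of macrolactones to carbocycles and the Ireland–Claisen rearrangement of open-chain esters of Baylis–Hillman-type alcohols; new is the dilactone-to-lactone case with a two-atom O–C(=O) tether. The five-membered ring closes by a 5-(enolexo)-endo-trig C–C bond formation at the arylidene carbon, unfavourable as an ionic step but open here because bond making and C–O breaking are synchronous in a bicyclo[3.2.1]octane-like chair array, the only array compatible with the O4–C5(=O) link between the enol carbon and the central allyl carbon. The benzylic centre (oxolane C3) is set by C7: A(1,3) strain with the arylidene aryl holds the C7–H bond in the alkene plane, so the C7 aryl points outward (giving the Z-arylidene) and the new bond forms on the face from which C7–O1 leaves; oxolane C2 is set by the ring-enforced ketene acetal geometry (O1 and O4 cis on C2=C3) within that chair, which places CO2SiMe3 cis to the C3 aryl. The step needs O-silylation to outrun Chan-type O-to-C acyl shift of the free Li enolate, secured by having TMSCl present during deprotonation, and [3,3] shift to outrun silyl migration or ionisation at C7, secured by neutral thermal conditions and helped by the acrylate carbonyl on the central allyl carbon and the electron-rich aryl on C7.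

Step 7
Reactants: 11 (2S,3R,4Z)-3-[3,4-bis(benzyloxy)phenyl]-4-{[3,4-bis(benzyloxy)phenyl]methylidene}-5-oxooxolane-2-carboxylic acid
Product: 12 methyl (2S,3R,4Z)-3-[3,4-bis(benzyloxy)phenyl]-4-{[3,4-bis(benzyloxy)phenyl]methylidene}-5-oxooxolane-2-carboxylate
Conditions: TMSCHN2, toluene/MeOH (4:1), 0 °C
Reagents that add atoms: (trimethylsilyl)diazomethane, C[Si](C)(C)C=[N+]=[N-]
Why: Methyl esterification of a carboxylic acid with a diazoalkane (protonation, then SN2 by the carboxylate) under neutral conditions, which avoids base that could epimerise the cis C2 centre or move the exocyclic alkene into the ring.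

Step 8
Reactants: 12 methyl (2S,3R,4Z)-3-[3,4-bis(benzyloxy)phenyl]-4-{[3,4-bis(benzyloxy)phenyl]methylidene}-5-oxooxolane-2-carboxylate
Product: 13 methyl (2S,3R,4Z)-3-(3,4-dihydroxyphenyl)-4-[(3,4-dihydroxyphenyl)methylidene]-5-oxooxolane-2-carboxylate
Conditions: BCl3 (10 equiv), pentamethylbenzene (12 equiv), CH2Cl2, −78 °C; MeOH quench
Reagents that add atoms: none
Why: Lewis-acid cleavage of aryl benzyl ethers with BCl3 and pentamethylbenzene as a non-basic benzyl cation scavenger at −78 °C; the methyl ester, lactone and trisubstituted alkene should survive and no stereocentre is touched.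

**Compound list**

1 | 3,4-bis(benzyloxy)benzaldehyde | O=Cc1ccc(OCc2ccccc2)c(OCc2ccccc2)c1 | starting material
2 | 1,2-bis(benzyloxy)-4-ethynylbenzene | C#Cc1ccc(OCc2ccccc2)c(OCc2ccccc2)c1 | intermediate
3 | alkynyl(methyl)zinc: {[3,4-bis(benzyloxy)phenyl]ethynyl}(methyl)zinc | C[Zn]C#Cc1ccc(OCc2ccccc2)c(OCc2ccccc2)c1 | intermediate
4 | (1R)-1,3-bis[3,4-bis(benzyloxy)phenyl]prop-2-yn-1-ol | O[C@@H](C#Cc1ccc(OCc2ccccc2)c(OCc2ccccc2)c1)c1ccc(OCc2ccccc2)c(OCc2ccccc2)c1 | intermediate
5 | (2E)-3-[3,4-bis(benzyloxy)phenyl]-2-{(R)-[3,4-bis(benzyloxy)phenyl](hydroxy)methyl}prop-2-enoic acid | O[C@@H](/C(=C\c1ccc(OCc2ccccc2)c(OCc2ccccc2)c1)C(=O)O)c1ccc(OCc2ccccc2)c(OCc2ccccc2)c1 | intermediate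
6 | mixed anhydride: bromoacetic (2E)-3-[3,4-bis(benzyloxy)phenyl]-2-{(R)-[3,4-bis(benzyloxy)phenyl](hydroxy)methyl}prop-2-enoic anhydride | O[C@@H](/C(=C\c1ccc(OCc2ccccc2)c(OCc2ccccc2)c1)C(=O)OC(=O)CBr)c1ccc(OCc2ccccc2)c(OCc2ccccc2)c1 | intermediate
7 | (2E)-3-[3,4-bis(benzyloxy)phenyl]-2-{(R)-[3,4-bis(benzyloxy)phenyl][(bromoacetyl)oxy]methyl}prop-2-enoic acid | BrCC(=O)O[C@@H](/C(=C\c1ccc(OCc2ccccc2)c(OCc2ccccc2)c1)C(=O)O)c1ccc(OCc2ccccc2)c(OCc2ccccc2)c1 | intermediate
8 | (6E,7R)-7-[3,4-bis(benzyloxy)phenyl]-6-{[3,4-bis(benzyloxy)phenyl]methylidene}-1,4-dioxepane-2,5-dione | O=C1COC(=O)/C(=C/c2ccc(OCc3ccccc3)c(OCc3ccccc3)c2)[C@@H](c2ccc(OCc3ccccc3)c(OCc3ccccc3)c2)O1 | intermediate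
9 | silyl ketene acetal: (6E,7R)-7-[3,4-bis(benzyloxy)phenyl]-6-{[3,4-bis(benzyloxy)phenyl]methylidene}-2-[(trimethylsilyl)oxy]-6,7-dihydro-5H-1,4-dioxepin-5-one | C[Si](C)(C)OC1=COC(=O)/C(=C/c2ccc(OCc3ccccc3)c(OCc3ccccc3)c2)[C@@H](c2ccc(OCc3ccccc3)c(OCc3ccccc3)c2)O1 | intermediate
10 | trimethylsilyl ester: trimethylsilyl (2S,3R,4Z)-3-[3,4-bis(benzyloxy)phenyl]-4-{[3,4-bis(benzyloxy)phenyl]methylidene}-5-oxooxolane-2-carboxylate | C[Si](C)(C)OC(=O)[C@H]1OC(=O)/C(=C\c2ccc(OCc3ccccc3)c(OCc3ccccc3)c2)[C@H]1c1ccc(OCc2ccccc2)c(OCc2ccccc2)c1 | intermediate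
11 | (2S,3R,4Z)-3-[3,4-bis(benzyloxy)phenyl]-4-{[3,4-bis(benzyloxy)phenyl]methylidene}-5-oxooxolane-2-carboxylic acid | OC(=O)[C@H]1OC(=O)/C(=C\c2ccc(OCc3ccccc3)c(OCc3ccccc3)c2)[C@H]1c1ccc(OCc2ccccc2)c(OCc2ccccc2)c1 | intermediate
12 | methyl (2S,3R,4Z)-3-[3,4-bis(benzyloxy)phenyl]-4-{[3,4-bis(benzyloxy)phenyl]methylidene}-5-oxooxolane-2-carboxylate | COC(=O)[C@H]1OC(=O)/C(=C\c2ccc(OCc3ccccc3)c(OCc3ccccc3)c2)[C@H]1c1ccc(OCc2ccccc2)c(OCc2ccccc2)c1 | intermediate
13 | methyl (2S,3R,4Z)-3-(3,4-dihydroxyphenyl)-4-[(3,4-dihydroxyphenyl)methylidene]-5-oxooxolane-2-carboxylate | COC(=O)[C@H]1OC(=O)/C(=C\c2ccc(O)c(O)c2)[C@H]1c1ccc(O)c(O)c1 | target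

**Totals and risks**

Total step count: 8. Longest linear sequence: 8 steps (1 to 13).

Steps most likely to fail:

1. Step 6 (proposed new method). The doubly constrained transition state may lie too high, so that ketene acetal 9 undergoes silyl migration or ionisation at C7 before the [3,3] shift, or the free enolate undergoes acyl shift before it is silylated. The fallback uses known chemistry (open-chain chelate-controlled Ireland–Claisen rearrangement, then lactonisation with inversion); it sets out from 5 and returns at 12. Esterification of 5 with TMSCHN2 gives the hydroxy methyl ester F1. Coupling with [(4-methoxybenzyl)oxy]acetic acid (EDC, catalytic DMAP, CH2Cl2) gives the glycolate ester F2. LiN(SiMe3)2 then TMSCl (THF, −78 °C to rt) gives the pentenoic acid F3; the benzylic centre and Z-alkene are as in the main route, but the oxygen-bearing centre is opposite, because the open-chain ketene acetal holds the α-oxygen trans to the allylic oxygen. TMSCHN2 gives the diester F4. DDQ (CH2Cl2/pH 7 buffer) removes the 4-methoxybenzyl group to give the hydroxy diester F5. Tf2O/2,6-lutidine (CH2Cl2, −78 °C) gives the triflate F6, which on warming is displaced with inversion by the carbonyl oxygen of the neighbouring acrylate methyl ester (5-exo-tet) with loss of its methyl group, giving 12.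

2. Step 3. Carboxylation may occur at the wrong alkyne carbon or be disturbed by the ROZnEt group, or the syn-adduct may lose geometric purity. The fallback makes the carbinol–alkene C–C bond instead of the C–CO2H bond; it sets out from 1 and returns at 5. One-pot bromination–Wittig olefination (ethyl (triphenylphosphoranylidene)acetate, NBS, CH2Cl2, −20 °C, then K2CO3 and 1) gives the Z-bromoacrylate F7, with the aryl trans to the ester. Nozaki–Hiyama–Kishi coupling of F7 with a second portion of 1 (CrCl2, catalytic NiCl2, chiral oxazoline–sulfonamide ligand, Et3N, THF) gives the hydroxy ethyl ester F8; the alkenyl–CrCl2 species should add with retention of alkene geometry, and the ligand is chosen for Si-face attack. LiOH (THF/H2O) gives 5.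

3. Step 5. Intermolecular alkylation (oligomers, the fourteen-membered dimer) or hydrolysis of the bromoacetate may outrun the seven-membered ring closure. The fallback closes the ring by acylation of the carbinol oxygen instead of carboxylate alkylation; it sets out from 5 and returns at 8. KHCO3 and allyl bromoacetate in DMF give the allyl diester F9. Pd(PPh3)4 and morpholine (THF) give the seco acid F10. Lactonisation with 2-methyl-6-nitrobenzoic anhydride, DMAP and Et3N (CH2Cl2, slow addition) gives 8.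

**Further compounds**

F1 | step 6 | hydroxy methyl ester: methyl (2E)-3-[3,4-bis(benzyloxy)phenyl]-2-{(R)-[3,4-bis(benzyloxy)phenyl](hydroxy)methyl}prop-2-enoate | O[C@@H](/C(=C\c1ccc(OCc2ccccc2)c(OCc2ccccc2)c1)C(=O)OC)c1ccc(OCc2ccccc2)c(OCc2ccccc2)c1
F2 | step 6 | glycolate ester: methyl (2E)-3-[3,4-bis(benzyloxy)phenyl]-2-{(R)-[3,4-bis(benzyloxy)phenyl]({[(4-methoxybenzyl)oxy]acetyl}oxy)methyl}prop-2-enoate | COc1ccc(COCC(=O)O[C@@H](/C(=C\c2ccc(OCc3ccccc3)c(OCc3ccccc3)c2)C(=O)OC)c2ccc(OCc3ccccc3)c(OCc3ccccc3)c2)cc1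
F3 | step 6 | pentenoic acid: (2R,3R,4Z)-3,5-bis[3,4-bis(benzyloxy)phenyl]-4-(methoxycarbonyl)-2-[(4-methoxybenzyl)oxy]pent-4-enoic acid | OC(=O)[C@H](OCc1ccc(OC)cc1)[C@H](c1ccc(OCc2ccccc2)c(OCc2ccccc2)c1)/C(C(=O)OC)=C/c1ccc(OCc2ccccc2)c(OCc2ccccc2)c1
F4 | step 6 | diester: methyl (2R,3R,4Z)-3,5-bis[3,4-bis(benzyloxy)phenyl]-4-(methoxycarbonyl)-2-[(4-methoxybenzyl)oxy]pent-4-enoate | COC(=O)[C@H](OCc1ccc(OC)cc1)[C@H](c1ccc(OCc2ccccc2)c(OCc2ccccc2)c1)/C(C(=O)OC)=C/c1ccc(OCc2ccccc2)c(OCc2ccccc2)c1
F5 | step 6 | hydroxy diester: methyl (2R,3R,4Z)-3,5-bis[3,4-bis(benzyloxy)phenyl]-2-hydroxy-4-(methoxycarbonyl)pent-4-enoate | COC(=O)[C@H](O)[C@H](c1ccc(OCc2ccccc2)c(OCc2ccccc2)c1)/C(C(=O)OC)=C/c1ccc(OCc2ccccc2)c(OCc2ccccc2)c1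
F6 | step 6 | triflate: methyl (2R,3R,4Z)-3,5-bis[3,4-bis(benzyloxy)phenyl]-4-(methoxycarbonyl)-2-{[(trifluoromethyl)sulfonyl]oxy}pent-4-enoate | COC(=O)[C@H](OS(=O)(=O)C(F)(F)F)[C@H](c1ccc(OCc2ccccc2)c(OCc2ccccc2)c1)/C(C(=O)OC)=C/c1ccc(OCc2ccccc2)c(OCc2ccccc2)c1
F7 | step 3 | Z-bromoacrylate: ethyl (2Z)-3-[3,4-bis(benzyloxy)phenyl]-2-bromoprop-2-enoate | CCOC(=O)/C(Br)=C/c1ccc(OCc2ccccc2)c(OCc2ccccc2)c1
F8 | step 3 | hydroxy ethyl ester: ethyl (2E)-3-[3,4-bis(benzyloxy)phenyl]-2-{(R)-[3,4-bis(benzyloxy)phenyl](hydroxy)methyl}prop-2-enoate | O[C@@H](/C(=C\c1ccc(OCc2ccccc2)c(OCc2ccccc2)c1)C(=O)OCC)c1ccc(OCc2ccccc2)c(OCc2ccccc2)c1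
F9 | step 5 | allyl diester: 2-oxo-2-(prop-2-en-1-yloxy)ethyl (2E)-3-[3,4-bis(benzyloxy)phenyl]-2-{(R)-[3,4-bis(benzyloxy)phenyl](hydroxy)methyl}prop-2-enoate | O[C@@H](/C(=C\c1ccc(OCc2ccccc2)c(OCc2ccccc2)c1)C(=O)OCC(=O)OCC=C)c1ccc(OCc2ccccc2)c(OCc2ccccc2)c1
F10 | step 5 | seco acid: {[(2E)-3-[3,4-bis(benzyloxy)phenyl]-2-{(R)-[3,4-bis(benzyloxy)phenyl](hydroxy)methyl}prop-2-enoyl]oxy}acetic acid | O[C@@H](/C(=C\c1ccc(OCc2ccccc2)c(OCc2ccccc2)c1)C(=O)OCC(=O)O)c1ccc(OCc2ccccc2)c(OCc2ccccc2)c1
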